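**Retrosynthetic overview**

1. Target ⇐ acetylation/desilylation of 38. The C1=C10 bond and 5β‑H of 38 come from Pd‑catalysed hydrogenolysis of a 1α‑formate of a 5(10)‑ene with 1,3‑transposition, and that formate comes from the 1‑oxo‑5(10)‑ene 34.
2. Ring A (C1–C5, C10) is closed last by a [4+2] cycloaddition that forms C2–C3 and C4–C5. The feature that allows this: ring A is a cyclohexene whose C1=C10 bond lies between O‑bearing C2 and ring‑fusion C5, with the acyl‑bearing quaternary C4 in a 1,4‑relation to C1. With a temporary silyloxy group on C1 it is the adduct of the diene C5=C10–C1(OSi)=C2(OAc) and 2‑methylacrolein (C3=C4 with C18, C19).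
3. The cycloaddition sets C4 and C2. Its C5 centre is erased (step 11) and re‑set from C1/C2 (steps 14–16), which also removes the temporary C1 oxygen.
4. Ring B comes first, from 2‑methylcyclohexenone: Cu‑catalysed asymmetric conjugate methylation (C8), then trans‑alkylation of the enolate (C9) with an (R)‑citronellol‑derived iodide (C13). Ketone → enol triflate → acetyl → α'‑acetoxy enone → silyl dienol ether.
5. Order of rings: ring B (from the cyclohexenone), then ring A (step 10).

Key step: step 10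

Remark (assumption): halimane numbering is used for the bicyclic compounds (ring A = C1–C5 + C10; ring B = C5–C10; side chain C11–C16; C17 on C8; C18 = carbonyl carbon and C19 = methyl on C4; C20 = methyl on C9). β is the face that carries H‑5, C‑11, the C‑18 carbonyl and the 2‑acetoxy group in the target, α the face of the three ring methyl groups. Where a ligand or catalyst antipode is needed, the one that gives the drawn configuration is meant; both antipodes are available.

**Route**

Step 1
Reactants: 1 (R)-citronellol; 2 tert-butyl(chloro)diphenylsilane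
Product: 3 (R)-citronellol TBDPS ether
Conditions: imidazole, DMF, rt
Reagents that add atoms: tert-butyl(chloro)diphenylsilane, CC(C)(C)[Si](Cl)(c1ccccc1)c1ccccc1
Why: Silylation of a primary alcohol gives a TBDPS ether that should carry O‑15 through the enolate, Lewis‑acid and oxidation steps, while C13 is bought with the starting material.

Step 2
Reactants: 3 (R)-citronellol TBDPS ether; 4 ozone; 5 sodium chlorite
Product: 7 (4R)-6-(TBDPS-oxy)-4-methylhexanoic acid, via aldehyde 6 (not isolated)
Conditions: O3, CH2Cl2, −78 °C; Me2S; then NaClO2, NaH2PO4, 2-methyl-2-butene, t-BuOH/H2O, rt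
Reagents that add atoms: ozone, [O-][O+]=O; sodium chlorite, [Na+].[O-]Cl=O
Why: Ozonolysis of the trisubstituted alkene followed by Pinnick oxidation should give the acid without touching the remote stereocentre or the aryl groups on silicon.

Step 3
Reactants: 7 (4R)-6-(TBDPS-oxy)-4-methylhexanoic acid; 8 iodine
Product: 10 (3S)-5-iodo-3-methylpentyl TBDPS ether, via acyl hypoiodite 9 (not isolated)
Conditions: PhI(OAc)2, I2, cyclohexane, hν (W lamp), reflux
Reagents that add atoms: iodine, II
Why: Suárez iododecarboxylation (a radical Hunsdiecker‑type reaction) removes the one surplus carbon and gives the primary iodide directly.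

Step 4
Reactants: 11 2-methylcyclohex-2-en-1-one; 12 trimethylaluminium; 13 trimethylsilyl triflate
Product: 15 {[(3R)-2,3-dimethylcyclohex-1-en-1-yl]oxy}trimethylsilane, via aluminium enolate 14 (not isolated)
Conditions: CuTC (2 mol %), chiral phosphoramidite (4 mol %), Me3Al, Et2O, −30 °C; then TMSOTf, THF, −30 → 0 °C
Reagents that add atoms: trimethylaluminium, C[Al](C)C; trimethylsilyl triflate, C[Si](C)(C)OS(=O)(=O)C(F)(F)F
Why: Copper‑catalysed asymmetric conjugate addition to a 2‑substituted cyclohexenone sets C8 by catalyst control, and O‑silylation stores the regiodefined tetrasubstituted enolate.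

Step 5
Reactants: 15 {[(3R)-2,3-dimethylcyclohex-1-en-1-yl]oxy}trimethylsilane; 10 (3S)-5-iodo-3-methylpentyl TBDPS ether
Product: 17 (2S,3R)-2,3-dimethyl-2-[(3R)-3-methyl-5-(TBDPS-oxy)pentyl]cyclohexan-1-one, via lithium enolate 16 (not isolated)
Conditions: MeLi, THF, 0 °C; then 10, HMPA, −78 °C → rt
Reagents that add atoms: iodide 10, ICC[C@@H](C)CCO[Si](c1ccccc1)(c1ccccc1)C(C)(C)C
Why: Alkylation of a regiodefined lithium enolate, in which the electrophile should enter anti to the adjacent C8 methyl group, so the side chain is trans and the two methyl groups cis at C9 (minor diastereomers, including those from imperfect ee in step 4, are removable here by chromatography).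

Step 6
Reactants: 17 (2S,3R)-2,3-dimethyl-2-[(3R)-3-methyl-5-(TBDPS-oxy)pentyl]cyclohexan-1-one; 18 N-phenylbis(trifluoromethanesulfonimide)
Product: 20 (5R,6S)-5,6-dimethyl-6-[(3R)-3-methyl-5-(TBDPS-oxy)pentyl]cyclohex-1-en-1-yl triflate, via potassium enolate 19 (not isolated)
Conditions: KHMDS, THF, −78 °C; then PhNTf2, −78 → 0 °C
Reagents that add atoms: N-phenylbis(trifluoromethanesulfonimide), FC(F)(F)S(=O)(=O)N(c1ccccc1)S(=O)(=O)C(F)(F)F
Why: Enol triflate formation is regiospecific because the ketone has α‑hydrogens only on the C5 side.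

Step 7
Reactants: 20 enol triflate; 21 tributyl(1-ethoxyvinyl)stannane; 22 water
Product: 24 1-{(5R,6S)-5,6-dimethyl-6-[(3R)-3-methyl-5-(TBDPS-oxy)pentyl]cyclohex-1-en-1-yl}ethan-1-one, via 2-ethoxy diene 23 (not isolated)
Conditions: Pd(PPh3)4 (5 mol %), LiCl, THF, reflux; then 1 M HCl, rt
Reagents that add atoms: tributyl(1-ethoxyvinyl)stannane, CCOC(=C)[Sn](CCCC)(CCCC)CCCC; water, O
Why: Stille coupling of an enol triflate with an acetyl‑anion equivalent, then hydrolysis of the enol ether, attaches C1 and C2 as a conjugated methyl ketone.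

Step 8
Reactants: 24 methyl enone; 25 manganese(III) acetate
Product: 26 2-oxo-2-{(5R,6S)-5,6-dimethyl-6-[(3R)-3-methyl-5-(TBDPS-oxy)pentyl]cyclohex-1-en-1-yl}ethyl acetate
Conditions: Mn(OAc)3·2H2O, benzene, reflux (Dean–Stark)
Reagents that add atoms: manganese(III) acetate, CC(=O)[O-].CC(=O)[O-].CC(=O)[O-].[Mn+3]
Why: Mn(III)‑mediated α'‑acetoxylation of an α,β‑unsaturated ketone should place the C2 acetate of the target at the only α' position.

Step 9
Reactants: 26 α'-acetoxy enone; 27 tert-butyldimethylsilyl triflate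
Product: 28 (Z)-2-(TBS-oxy)-2-{(5R,6S)-5,6-dimethyl-6-[(3R)-3-methyl-5-(TBDPS-oxy)pentyl]cyclohex-1-en-1-yl}ethenyl acetate
Conditions: TBSOTf, Et3N, CH2Cl2, −78 → 0 °C
Reagents that add atoms: tert-butyldimethylsilyl triflate, CC(C)(C)[Si](C)(C)OS(=O)(=O)C(F)(F)F
Why: Soft enolisation toward the only α'‑hydrogens gives the cross‑conjugated 2‑silyloxy diene, and the (Z)‑enol ether (acetoxy trans to the bulky ring) is expected, which leaves hydrogen at the inside position of C2.

Step 10
Reactants: 28 (Z)-1-acetoxy-2-silyloxy diene; 29 2-methylacrolein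
Product: 30 (2R,4S,5R,8R,9S,13R)-2-acetoxy-1-(TBS-oxy)-15-(TBDPS-oxy)halim-1(10)-en-18-al (2β-OAc; 18-CHO β; 5α-H)
Conditions: 2-methylacrolein (3 equiv), o-tolyl-CBS oxazaborolidine·Tf2NH (20 mol %), CH2Cl2, −78 → −40 °C; Et3N quench
Reagents that add atoms: 2-methylacrolein, CC(=C)C=O
Why: This is a Lewis‑acid‑catalysed, concerted but asynchronous [4+2] cycloaddition of normal electron demand that closes ring A by forming C2–C3 and C4–C5 through a boat‑like six‑membered transition state; the closest known reaction type is the oxazaborolidinium‑catalysed Diels–Alder reaction of 2‑silyloxy‑1,3‑dienes with 2‑methylacrolein. Regiochemistry follows from the C1 silyloxy group, which makes the enol‑ether carbon C2 the nucleophilic terminus (it outweighs the weakly donating C2 acetate), so C2 bonds to the β‑CH2 of the enal (C3) and the quaternary C4 is joined to C5. C4 is fixed by the enal face that the catalyst leaves open, and the endo mode (formyl under the diene, usual for 1‑acyloxy dienes, which have no bridging CH2 to reverse it) ties that face to attack on the β face of the diene, which puts the outside 2‑acetoxy group and the formyl group cis (2β‑OAc, 18‑CHO β, 19‑CH3 α). The β face is also the one the substrate should prefer, because with the 8‑methyl equatorial the cis 9‑methyl is pseudoaxial on the α face, 1,3 to the C5 terminus, so catalyst and substrate are matched. The C5 centre made here (5α‑H) need not be controlled, since it becomes sp2 in step 11 and is re‑made in step 16. The step therefore needs regio‑, endo‑ and facial selectivity, secured by the C1 silyloxy group, the acyloxy‑diene/enal pairing, and the catalyst together with the 9α‑methyl, and the (Z)‑enol geometry keeps the s‑cis diene accessible.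

Step 11
Reactants: 30 cycloadduct
Product: 31 (2R,4S,8R,9S,13R)-2-acetoxy-1-oxo-15-(TBDPS-oxy)halim-5(10)-en-18-al
Conditions: DDQ, 2,4,6-collidine, benzene, 0 °C → rt
Reagents that add atoms: none
Why: DDQ dehydrogenation of a silyl enol ether (hydride abstraction from the allylic C5–H, then loss of silicon) should give the tetrasubstituted C5=C10 enone, which erases the C5 centre of the cycloadduct and turns the C1 oxygen into a handle for transposition.

Step 12
Reactants: 31 enone aldehyde; 5 sodium chlorite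
Product: 32 (2R,4S,8R,9S,13R)-2-acetoxy-1-oxo-15-(TBDPS-oxy)halim-5(10)-en-18-oic acid
Conditions: NaClO2, NaH2PO4, 2-methyl-2-butene, t-BuOH/H2O, rt
Reagents that add atoms: sodium chlorite, [Na+].[O-]Cl=O
Why: Pinnick oxidation of a non‑enolisable neopentyl aldehyde, run after step 11 so that no silyl enol ether is exposed to hypochlorite.

Step 13
Reactants: 32 acid; 33 (trimethylsilyl)diazomethane
Product: 34 methyl (2R,4S,8R,9S,13R)-2-acetoxy-1-oxo-15-(TBDPS-oxy)halim-5(10)-en-18-oate
Conditions: TMSCHN2, MeOH/toluene, 0 °C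
Reagents that add atoms: (trimethylsilyl)diazomethane, C[Si](C)(C)C=[N+]=[N-]
Why: Neutral esterification with a diazoalkane avoids base, which could epimerise C2 of the α‑acetoxy ketone.

Step 14
Reactants: 34 keto ester
Product: 35 methyl (1R,2R,4S,8R,9S,13R)-2-acetoxy-1-hydroxy-15-(TBDPS-oxy)halim-5(10)-en-18-oate (1α-OH)
Conditions: NaBH4, CeCl3·7H2O, MeOH, −78 °C
Reagents that add atoms: none
Why: Luche 1,2‑reduction, in which ring A should sit as the half‑chair with C3 as flap (2‑OAc pseudoequatorial, 4α‑methyl axial, ester equatorial) so that axial hydride delivery from the β face gives the 1α (equatorial) alcohol trans to the acetate.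

Step 15
Reactants: 35 allylic alcohol; 36 acetic formic anhydride
Product: 37 methyl (1R,2R,4S,8R,9S,13R)-2-acetoxy-1-formyloxy-15-(TBDPS-oxy)halim-5(10)-en-18-oate
Conditions: HCO2Ac, pyridine, CH2Cl2, 0 °C
Reagents that add atoms: acetic formic anhydride, CC(=O)OC=O
Why: Formylation of the secondary allylic alcohol with a small mixed anhydride, with retention at C1, prepares the substrate for hydride transfer from formate.

Step 16
Reactants: 37 allylic formate
Product: 38 methyl (2R,4S,5S,8R,9S,13R)-2-acetoxy-15-(TBDPS-oxy)halim-1(10)-en-18-oate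
Conditions: Pd(OAc)2 (5 mol %), n-Bu3P (5 mol %), THF, rt → 50 °C
Reagents that add atoms: none
Why: Tsuji–Mandai hydrogenolysis of an allylic formate, in which Pd(0) ionises the 1α‑formate with inversion onto the β face of the C1–C10–C5 allyl unit and, after loss of CO2, hydride passes from palladium to the more substituted terminus C5 on that face, giving 5β‑H and returning the double bond to C1=C10.

Step 17
Reactants: 38 silyl ether
Product: 39 methyl (2R,4S,5S,8R,9S,13R)-2-acetoxy-15-hydroxyhalim-1(10)-en-18-oate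
Conditions: TBAF, AcOH, THF, rt
Reagents that add atoms: none
Why: Buffered fluoride desilylation frees the primary alcohol while the 2‑acetate and methyl ester stay intact.

Step 18
Reactants: 39 primary alcohol; 40 acetic anhydride
Product: 41 methyl (2R,4S,5S,8R,9S,13R)-2,15-diacetoxyhalim-1(10)-en-18-oate (target)
Conditions: Ac2O, pyridine, DMAP (cat.), CH2Cl2, rt
Reagents that add atoms: acetic anhydride, CC(=O)OC(C)=O
Why: Acetylation of the primary alcohol completes the target.

**Compound list**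

1 | (R)-citronellol | CC(C)=CCC[C@@H](C)CCO | starting material
2 | tert-butyl(chloro)diphenylsilane | CC(C)(C)[Si](Cl)(c1ccccc1)c1ccccc1 | starting material
3 | (R)-citronellol TBDPS ether | CC(C)=CCC[C@@H](C)CCO[Si](c1ccccc1)(c1ccccc1)C(C)(C)C | intermediate
4 | ozone | [O-][O+]=O | starting material
5 | sodium chlorite | [Na+].[O-]Cl=O | starting material
6 | (4R)-6-(TBDPS-oxy)-4-methylhexanal | O=CCC[C@@H](C)CCO[Si](c1ccccc1)(c1ccccc1)C(C)(C)C | intermediate
7 | (4R)-6-(TBDPS-oxy)-4-methylhexanoic acid | OC(=O)CC[C@@H](C)CCO[Si](c1ccccc1)(c1ccccc1)C(C)(C)C | intermediate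
8 | iodine | II | starting material
9 | acyl hypoiodite of 7 | O=C(OI)CC[C@@H](C)CCO[Si](c1ccccc1)(c1ccccc1)C(C)(C)C | intermediate
10 | tert-butyl{[(3S)-5-iodo-3-methylpentyl]oxy}diphenylsilane | ICC[C@@H](C)CCO[Si](c1ccccc1)(c1ccccc1)C(C)(C)C | intermediate
11 | 2-methylcyclohex-2-en-1-one | CC1=CCCCC1=O | starting material
12 | trimethylaluminium | C[Al](C)C | starting material
13 | trimethylsilyl triflate | C[Si](C)(C)OS(=O)(=O)C(F)(F)F | starting material
14 | dimethylaluminium (3R)-2,3-dimethylcyclohex-1-en-1-olate | C[C@@H]1CCCC(O[Al](C)C)=C1C | intermediate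
15 | {[(3R)-2,3-dimethylcyclohex-1-en-1-yl]oxy}trimethylsilane | C[C@@H]1CCCC(O[Si](C)(C)C)=C1C | intermediate
16 | lithium (3R)-2,3-dimethylcyclohex-1-en-1-olate | C[C@@H]1CCCC(O[Li])=C1C | intermediate
17 | (2S,3R)-2,3-dimethyl-2-[(3R)-3-methyl-5-(TBDPS-oxy)pentyl]cyclohexan-1-one | O=C1CCC[C@@H](C)[C@]1(C)CC[C@@H](C)CCO[Si](c2ccccc2)(c2ccccc2)C(C)(C)C | intermediate
18 | N-phenylbis(trifluoromethanesulfonimide) | FC(F)(F)S(=O)(=O)N(c1ccccc1)S(=O)(=O)C(F)(F)F | starting material
19 | potassium enolate of 17 | [K]OC1=CCC[C@@H](C)[C@]1(C)CC[C@@H](C)CCO[Si](c2ccccc2)(c2ccccc2)C(C)(C)C | intermediate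
20 | (5R,6S)-5,6-dimethyl-6-[(3R)-3-methyl-5-(TBDPS-oxy)pentyl]cyclohex-1-en-1-yl triflate | FC(F)(F)S(=O)(=O)OC1=CCC[C@@H](C)[C@]1(C)CC[C@@H](C)CCO[Si](c2ccccc2)(c2ccccc2)C(C)(C)C | intermediate
21 | tributyl(1-ethoxyvinyl)stannane | CCOC(=C)[Sn](CCCC)(CCCC)CCCC | starting material
22 | water | O | starting material
23 | 2-ethoxy diene (ethoxyvinyl coupling product of 20) | CCOC(=C)C1=CCC[C@@H](C)[C@]1(C)CC[C@@H](C)CCO[Si](c2ccccc2)(c2ccccc2)C(C)(C)C | intermediate
24 | 1-{(5R,6S)-5,6-dimethyl-6-[(3R)-3-methyl-5-(TBDPS-oxy)pentyl]cyclohex-1-en-1-yl}ethan-1-one | CC(=O)C1=CCC[C@@H](C)[C@]1(C)CC[C@@H](C)CCO[Si](c2ccccc2)(c2ccccc2)C(C)(C)C | intermediate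
25 | manganese(III) acetate | CC(=O)[O-].CC(=O)[O-].CC(=O)[O-].[Mn+3] | starting material
26 | 2-oxo-2-{(5R,6S)-5,6-dimethyl-6-[(3R)-3-methyl-5-(TBDPS-oxy)pentyl]cyclohex-1-en-1-yl}ethyl acetate | CC(=O)OCC(=O)C1=CCC[C@@H](C)[C@]1(C)CC[C@@H](C)CCO[Si](c2ccccc2)(c2ccccc2)C(C)(C)C | intermediate
27 | tert-butyldimethylsilyl triflate | CC(C)(C)[Si](C)(C)OS(=O)(=O)C(F)(F)F | starting material
28 | (Z)-2-(TBS-oxy)-2-{(5R,6S)-5,6-dimethyl-6-[(3R)-3-methyl-5-(TBDPS-oxy)pentyl]cyclohex-1-en-1-yl}ethenyl acetate | CC(=O)O/C=C(\O[Si](C)(C)C(C)(C)C)C1=CCC[C@@H](C)[C@]1(C)CC[C@@H](C)CCO[Si](c2ccccc2)(c2ccccc2)C(C)(C)C | intermediate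
29 | 2-methylacrolein | CC(=C)C=O | starting material
30 | (2R,4S,5R,8R,9S,13R)-2-acetoxy-1-(TBS-oxy)-15-(TBDPS-oxy)halim-1(10)-en-18-al | O=C[C@@]1(C)C[C@@H](OC(C)=O)C(O[Si](C)(C)C(C)(C)C)=C2[C@H]1CC[C@@H](C)[C@]2(C)CC[C@@H](C)CCO[Si](c3ccccc3)(c3ccccc3)C(C)(C)C | intermediate
31 | (2R,4S,8R,9S,13R)-2-acetoxy-1-oxo-15-(TBDPS-oxy)halim-5(10)-en-18-al | O=C[C@@]1(C)C[C@@H](OC(C)=O)C(=O)C2=C1CC[C@@H](C)[C@]2(C)CC[C@@H](C)CCO[Si](c3ccccc3)(c3ccccc3)C(C)(C)C | intermediate
32 | (2R,4S,8R,9S,13R)-2-acetoxy-1-oxo-15-(TBDPS-oxy)halim-5(10)-en-18-oic acid | OC(=O)[C@@]1(C)C[C@@H](OC(C)=O)C(=O)C2=C1CC[C@@H](C)[C@]2(C)CC[C@@H](C)CCO[Si](c3ccccc3)(c3ccccc3)C(C)(C)C | intermediate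
33 | (trimethylsilyl)diazomethane | C[Si](C)(C)C=[N+]=[N-] | starting material
34 | methyl (2R,4S,8R,9S,13R)-2-acetoxy-1-oxo-15-(TBDPS-oxy)halim-5(10)-en-18-oate | COC(=O)[C@@]1(C)C[C@@H](OC(C)=O)C(=O)C2=C1CC[C@@H](C)[C@]2(C)CC[C@@H](C)CCO[Si](c3ccccc3)(c3ccccc3)C(C)(C)C | intermediate
35 | methyl (1R,2R,4S,8R,9S,13R)-2-acetoxy-1-hydroxy-15-(TBDPS-oxy)halim-5(10)-en-18-oate | COC(=O)[C@@]1(C)C[C@@H](OC(C)=O)[C@H](O)C2=C1CC[C@@H](C)[C@]2(C)CC[C@@H](C)CCO[Si](c3ccccc3)(c3ccccc3)C(C)(C)C | intermediate
36 | acetic formic anhydride | CC(=O)OC=O | starting material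
37 | methyl (1R,2R,4S,8R,9S,13R)-2-acetoxy-1-formyloxy-15-(TBDPS-oxy)halim-5(10)-en-18-oate | COC(=O)[C@@]1(C)C[C@@H](OC(C)=O)[C@H](OC=O)C2=C1CC[C@@H](C)[C@]2(C)CC[C@@H](C)CCO[Si](c3ccccc3)(c3ccccc3)C(C)(C)C | intermediate
38 | methyl (2R,4S,5S,8R,9S,13R)-2-acetoxy-15-(TBDPS-oxy)halim-1(10)-en-18-oate | COC(=O)[C@@]1(C)C[C@@H](OC(C)=O)C=C2[C@@H]1CC[C@@H](C)[C@]2(C)CC[C@@H](C)CCO[Si](c3ccccc3)(c3ccccc3)C(C)(C)C | intermediate
39 | methyl (2R,4S,5S,8R,9S,13R)-2-acetoxy-15-hydroxyhalim-1(10)-en-18-oate | COC(=O)[C@@]1(C)C[C@@H](OC(C)=O)C=C2[C@@H]1CC[C@@H](C)[C@]2(C)CC[C@@H](C)CCO | intermediate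
40 | acetic anhydride | CC(=O)OC(C)=O | starting material
41 | methyl (2R,4S,5S,8R,9S,13R)-2,15-diacetoxyhalim-1(10)-en-18-oate | COC(=O)[C@@]1(C)C[C@@H](OC(C)=O)C=C2[C@@H]1CC[C@@H](C)[C@]2(C)CC[C@@H](C)CCOC(C)=O | target

**Step count and risks**

Total step count: 18. Longest linear sequence: 17 steps (steps 1–3, then 5–18).

Most likely to fail, 1: step 10. The second bond (C4–C5, a quaternary carbon joining a carbon next to the fully substituted C10) may not close after the first C2–C3 bond, leaving an open‑chain Michael‑type product. Endo or facial selectivity may also erode, which would scramble C2 or C4. The fallback replaces the catalysed cycloaddition by an anionic stepwise annulation and sets out from 24. Kinetic deprotonation (LDA, THF, −78 °C) and addition of methyl methacrylate should give, by double Michael addition, the saturated keto ester methyl 1-oxo-15-(TBDPS-oxy)halimane-18-oate F1 (C4 epimers to be separated). Dehydrogenation with IBX (DMSO, 70 °C) should give the conjugated enone methyl 1-oxo-15-(TBDPS-oxy)halim-5(10)-en-18-oate F2. Mn(OAc)3 in benzene at reflux then introduces the 2‑acetoxy group and the route is rejoined at 34; the 2‑epimers would be separated and the unwanted one re‑equilibrated with DBU. This path is known chemistry but relies on chromatography for C4 and C2.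

Most likely to fail, 2: step 16. Positional or facial fidelity may be lost at the π‑allyl stage (hydride transfer to C1, or β‑hydride elimination to a diene), or the newly allylic 2‑acetate may be ionised by Pd(0). The fallback is a metal‑free reductive transposition through an allylic diazene and sets out from 35. Mitsunobu displacement with 2‑nitrobenzenesulfonylhydrazide (PPh3, DEAD, THF, −30 °C) should give, with inversion, the 1β‑sulfonylhydrazine F3. On warming this loses the sulfinic acid to give the 1β‑diazene F4, whose retro‑ene loss of N2 delivers hydrogen to the β face of C5 and rejoins the route at 38. Participation by the neighbouring acetate during the displacement is the point to watch on this path.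

Most likely to fail, 3: step 11. Hydride abstraction at a tertiary allylic C–H flanked by two quaternary carbons may be sluggish, or oxidation may start at C2–H instead. The fallback is ionic halogenation–elimination and sets out from 30. NBS (THF, 0 °C) should brominate the enol‑ether carbon C10 with loss of silicon to give the α‑bromo ketone F5. Dehydrobromination toward C5–H (DBU, toluene, rt) then rejoins the route at 31.

Further compounds
F1 | step 10 | methyl (4S,8R,9S,13R)-1-oxo-15-(TBDPS-oxy)halimane-18-oate (mixture at C5 and C10) | COC(=O)[C@@]1(C)CCC(=O)C2C1CC[C@@H](C)[C@]2(C)CC[C@@H](C)CCO[Si](c3ccccc3)(c3ccccc3)C(C)(C)C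
F2 | step 10 | methyl (4S,8R,9S,13R)-1-oxo-15-(TBDPS-oxy)halim-5(10)-en-18-oate | COC(=O)[C@@]1(C)CCC(=O)C2=C1CC[C@@H](C)[C@]2(C)CC[C@@H](C)CCO[Si](c3ccccc3)(c3ccccc3)C(C)(C)C
F3 | step 16 | methyl 2β-acetoxy-1β-[1-(2-nitrobenzenesulfonyl)hydrazinyl]-15-(TBDPS-oxy)halim-5(10)-en-18-oate | COC(=O)[C@@]1(C)C[C@@H](OC(C)=O)[C@@H](N(N)S(=O)(=O)c3ccccc3[N+](=O)[O-])C2=C1CC[C@@H](C)[C@]2(C)CC[C@@H](C)CCO[Si](c4ccccc4)(c4ccccc4)C(C)(C)C
F4 | step 16 | methyl 2β-acetoxy-1β-diazenyl-15-(TBDPS-oxy)halim-5(10)-en-18-oate | COC(=O)[C@@]1(C)C[C@@H](OC(C)=O)[C@@H](N=N)C2=C1CC[C@@H](C)[C@]2(C)CC[C@@H](C)CCO[Si](c3ccccc3)(c3ccccc3)C(C)(C)C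
F5 | step 11 | 2β-acetoxy-10-bromo-1-oxo-15-(TBDPS-oxy)-5α-halimane-18-al (mixture at C10) | O=C[C@@]1(C)C[C@@H](OC(C)=O)C(=O)C2(Br)[C@H]1CC[C@@H](C)[C@]2(C)CC[C@@H](C)CCO[Si](c3ccccc3)(c3ccccc3)C(C)(C)C
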